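The route rests on cutting the O2–C3 bond of the 1,2-dioxolane (O1, O2, C3, C4, C5) together with the CH2–C(=O) and C(=O)–OCH3 bonds of the side arm. One palladium-catalysed operation, peroxypalladation of a methallyl alkene followed by methoxycarbonylation, closes the ring, sets C3 and installs the ester. It exploits that C3 is fully substituted and lies one CH2 from the ester carbonyl, so the alkylpalladium on that CH2 lacks a β-hydrogen and has CO insertion as its only forward path. The precursor is an (S)-tertiary hydroperoxide bearing CH3, a methallyl group and a 7-(tert-butyldiphenylsilyloxy)heptyl chain, reached from a Sharpless epoxide by invertive perhydrolysis of an oxetane. The triene is attached last.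

Key step: step 13

Remarks on the chemistry (assumptions):
- The target is read as methyl 2-[(3R,5S)-3,5-dimethyl-5-[(7E,9E,12Z)-pentadeca-7,9,12-trien-1-yl]-1,2-dioxolan-3-yl]acetate, with the C5 chain and the C3 CH2CO2CH3 arm on opposite ring faces.
- Which antipode of the pyridine–oxazoline ligand is matched to (S)-22 cannot be predicted. The (S)-ligand is written; the (R)-ligand replaces it if it proves mismatched.
- The chain oxygen is carried as a tert-butyldiphenylsilyl ether, because it must survive Me3SiOTf/H2O2, aqueous acetic acid and trifluoroacetic acid in methanol.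
- The carbinol centre made in step 5 is carried as a mixture because it becomes sp2 in 18.
- The final diene is built from an enal and an alkyl sulfone, because that Julia–Kocienski pairing is the reliably E-selective one.

Step 1
Reactants: 1 non-8-yn-1-ol
Product: 2 tert-butyl(non-8-yn-1-yloxy)diphenylsilane
Conditions: TBDPSCl, imidazole, DMF, 0 °C to rt
Reagents that add atoms: tert-butyl(chloro)diphenylsilane, CC(C)(C)[Si](Cl)(c1ccccc1)c1ccccc1
Why: Imidazole-promoted silylation of a primary alcohol is routine and leaves the terminal alkyne untouched.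

Step 2
Reactants: 2 tert-butyl(non-8-yn-1-yloxy)diphenylsilane; 3 trimethylaluminium; 4 formaldehyde (as paraformaldehyde)
Product: 7 (2E)-10-[(tert-butyldiphenylsilyl)oxy]-3-methyldec-2-en-1-ol, via alkenyldimethylalane 5 (not isolated), via lithium alkenylalanate 6 (not isolated)
Conditions: Me3Al (2 equiv), Cp2ZrCl2 (0.2 equiv), CH2Cl2, 0 °C to rt; volatiles removed; n-BuLi, THF/hexane, −78 °C; (CH2O)n, −78 °C to rt; aq. NH4Cl
Reagents that add atoms: trimethylaluminium 3, C[Al](C)C (one CH3); formaldehyde 4, C=O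
Why: Negishi zirconium-catalysed methylalumination adds CH3 and Al syn across the terminal alkyne with CH3 on the internal carbon, and the derived alanate is hydroxymethylated with retention, which fixes the (E)-trisubstituted alkene.

Step 3
Reactants: 7 (2E)-10-[(tert-butyldiphenylsilyl)oxy]-3-methyldec-2-en-1-ol
Product: 8 [(2R,3R)-3-{7-[(tert-butyldiphenylsilyl)oxy]heptyl}-3-methyloxiran-2-yl]methanol
Conditions: Ti(OiPr)4 (0.1 equiv), D-(−)-diethyl tartrate (0.12 equiv), t-BuOOH (2 equiv, in decane), 4 Å molecular sieves, CH2Cl2, −20 °C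
Reagents that add atoms: tert-butyl hydroperoxide, CC(C)(C)OO (one O)
Why: Sharpless asymmetric epoxidation with the D-(−)-tartrate catalyst should deliver oxygen to the alkene face that gives the (2R,3R)-epoxide, setting the quaternary carbon that becomes C5 of the dioxolane (in the configuration that step 8 inverts).

Step 4
Reactants: 8 [(2R,3R)-3-{7-[(tert-butyldiphenylsilyl)oxy]heptyl}-3-methyloxiran-2-yl]methanol
Product: 9 (2S,3R)-3-{7-[(tert-butyldiphenylsilyl)oxy]heptyl}-3-methyloxirane-2-carbaldehyde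
Conditions: TEMPO (0.1 equiv), PhI(OAc)2 (1.2 equiv), CH2Cl2, rt
Reagents that add atoms: none
Why: Oxoammonium-mediated (TEMPO/PhI(OAc)2) oxidation of a primary alcohol is neutral, so the epoxide and silyl ether survive.

Step 5
Reactants: 9 (2S,3R)-3-{7-[(tert-butyldiphenylsilyl)oxy]heptyl}-3-methyloxirane-2-carbaldehyde; 10 methylmagnesium bromide
Product: 11 (1RS)-1-[(2R,3R)-3-{7-[(tert-butyldiphenylsilyl)oxy]heptyl}-3-methyloxiran-2-yl]ethan-1-ol
Conditions: MeMgBr (1.5 equiv), THF, −78 °C; aq. NH4Cl
Reagents that add atoms: methylmagnesium bromide 10, C[Mg]Br (CH3)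
Why: Grignard 1,2-addition to the aldehyde at −78 °C is much faster than epoxide opening, and the new carbinol centre may form as a mixture because it is erased at 18.

Step 6
Reactants: 11 (1RS)-1-[(2R,3R)-3-{7-[(tert-butyldiphenylsilyl)oxy]heptyl}-3-methyloxiran-2-yl]ethan-1-ol
Product: 12 (2RS,4R)-11-[(tert-butyldiphenylsilyl)oxy]-4-methylundecane-2,4-diol
Conditions: NaAlH2(OCH2CH2OCH3)2, THF, 0 °C to rt; aq. potassium sodium tartrate (KNaC4H4O6)
Reagents that add atoms: none
Why: Hydroxyl-directed reductive opening of a 2,3-epoxy alcohol delivers hydride from the oxygen-bound aluminate to the epoxide carbon next to the carbinol, giving the 1,3-diol without touching the quaternary C–O bond (4R).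

Step 7
Reactants: 12 (2RS,4R)-11-[(tert-butyldiphenylsilyl)oxy]-4-methylundecane-2,4-diol
Product: 14 tert-butyl({7-[(2R,4RS)-2,4-dimethyloxetan-2-yl]heptyl}oxy)diphenylsilane, via secondary mesylate 13 (not isolated)
Conditions: MsCl (1.1 equiv), Et3N (1.5 equiv), THF, −20 °C; then KOtBu (3 equiv), 0 °C to rt
Reagents that add atoms: methanesulfonyl chloride, CS(=O)(=O)Cl (its atoms stay in intermediate 13 and leave on ring closure)
Why: Selective sulfonylation of the secondary hydroxyl followed by intramolecular Williamson etherification (4-exo-tet) by the tertiary alkoxide closes the oxetane with retention at the quaternary carbon, which is only the nucleophile-bearing centre.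

Step 8
Reactants: 14 tert-butyl({7-[(2R,4RS)-2,4-dimethyloxetan-2-yl]heptyl}oxy)diphenylsilane; 15 hydrogen peroxide
Product: 16 (2RS,4S)-11-[(tert-butyldiphenylsilyl)oxy]-4-hydroperoxy-4-methylundecan-2-ol
Conditions: H2O2 (anhydrous, in Et2O, 10 equiv), Me3SiOTf (0.3 equiv), Et2O, −78 °C to −20 °C
Reagents that add atoms: hydrogen peroxide 15, OO
Why: Lewis-acid-promoted perhydrolysis of a 2,2-disubstituted oxetane opens the activated ring at the more substituted carbon in an SN2-like ion-pair pathway with inversion, turning the (R)-C–O centre into the (S)-C–OOH centre that becomes C5.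

Step 9
Reactants: 16 (2RS,4S)-11-[(tert-butyldiphenylsilyl)oxy]-4-hydroperoxy-4-methylundecan-2-ol
Product: 17 (2RS,4S)-11-[(tert-butyldiphenylsilyl)oxy]-4-[(2-methoxypropan-2-yl)peroxy]-4-methylundecan-2-ol
Conditions: 2-methoxypropene (1.2 equiv), PPTS (5 mol %), CH2Cl2, 0 °C
Reagents that add atoms: 2-methoxypropene, COC(C)=C
Why: Acid-catalysed peroxyketalisation should select the hydroperoxide, which is the better nucleophile toward the oxocarbenium ion and gives the more acid-stable adduct, over the hindered secondary hydroxyl.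

Step 10
Reactants: 17 (2RS,4S)-11-[(tert-butyldiphenylsilyl)oxy]-4-[(2-methoxypropan-2-yl)peroxy]-4-methylundecan-2-ol
Product: 18 (4S)-11-[(tert-butyldiphenylsilyl)oxy]-4-[(2-methoxypropan-2-yl)peroxy]-4-methylundecan-2-one
Conditions: Dess–Martin periodinane, pyridine, CH2Cl2, 0 °C to rt
Reagents that add atoms: none
Why: Dess–Martin oxidation of a secondary alcohol under buffered, non-basic conditions tolerates the peroxyketal and the silyl ether.

Step 11
Reactants: 18 (4S)-11-[(tert-butyldiphenylsilyl)oxy]-4-[(2-methoxypropan-2-yl)peroxy]-4-methylundecan-2-one; 19 methyltriphenylphosphonium bromide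
Product: 21 tert-butyl{[(8S)-8-[(2-methoxypropan-2-yl)peroxy]-8,10-dimethylundec-10-en-1-yl]oxy}diphenylsilane, via methylidenetriphenylphosphorane 20 (not isolated)
Conditions: Ph3PCH3Br (1.5 equiv), KOtBu (1.4 equiv), THF, 0 °C; then 18, −78 °C to 0 °C
Reagents that add atoms: methyltriphenylphosphonium bromide 19, C[P+](c1ccccc1)(c1ccccc1)c1ccccc1.[Br-] (CH2)
Why: Wittig methylenation should outrun deprotonation of the hindered CH2 between the carbonyl and the quaternary peroxy carbon, and the peroxyketal is inert to the ylide.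

Step 12
Reactants: 21 tert-butyl{[(8S)-8-[(2-methoxypropan-2-yl)peroxy]-8,10-dimethylundec-10-en-1-yl]oxy}diphenylsilane
Product: 22 tert-butyl{[(8S)-8-hydroperoxy-8,10-dimethylundec-10-en-1-yl]oxy}diphenylsilane
Conditions: AcOH/THF/H2O (3:1:1), rt
Reagents that add atoms: none
Why: Mild acid hydrolysis of the mixed peroxyketal frees the hydroperoxide, while the tert-butyldiphenylsilyl ether and the alkene withstand aqueous acetic acid.

Step 13
Reactants: 22 tert-butyl{[(8S)-8-hydroperoxy-8,10-dimethylundec-10-en-1-yl]oxy}diphenylsilane; 23 carbon monoxide; 24 methanol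
Product: 27 methyl 2-[(3R,5S)-5-{7-[(tert-butyldiphenylsilyl)oxy]heptyl}-3,5-dimethyl-1,2-dioxolan-3-yl]acetate, via alkylpalladium trifluoroacetate 25 (not isolated), via acylpalladium trifluoroacetate 26 (not isolated)
Conditions: Pd(OCOCF3)2 (10 mol %), (S)-tBu-pyox [2-((4S)-4-tert-butyl-4,5-dihydrooxazol-2-yl)pyridine] (12 mol %), p-benzoquinone (1.5 equiv), CO (1 atm), MeOH/CH2Cl2 (1:4), 0 °C to rt
Reagents that add atoms: carbon monoxide 23, [C-]#[O+]; methanol 24, CO
Why: Proposed new method: divalent palladium carrying the pyridine–oxazoline ligand binds the 1,1-disubstituted alkene of 22 and the C5 hydroperoxide oxygen adds anti to the metal at the internal alkene carbon, a 5-exo-trig closure that forms O2–C3 and the 1,2-dioxolane and leaves primary alkylpalladium 25 on the CH2 next to fully substituted C3; having no β-hydrogen, 25 inserts CO to give acylpalladium 26, methanol cleaves this to the ester, and p-benzoquinone returns zerovalent palladium to the divalent state. The closest known reaction types are the divalent-palladium cyclisation of unsaturated tertiary hydroperoxides to cyclic peroxides and the intramolecular alkoxypalladation–methoxycarbonylation of alkenols that gives ring-substituted methyl acetates. The new C3 stereocentre is fixed in the peroxypalladation: the chiral ligand selects the alkene face, and because peroxypalladation can revert by β-peroxide elimination while CO insertion cannot, material should drain through the alkylpalladium whose envelope keeps the CH2–Pd arm trans to the longer C5 substituent. Since C5 carries CH3 and a CH2 chain of similar size, the intrinsic 1,3-bias is expected to be small, so the ligand is the controlling element and any C3 epimer is to be removed by chromatography. The step needs the hydroperoxide rather than methanol as nucleophile, 5-exo rather than 6-endo closure and CO insertion rather than O–O reduction, which the intramolecular geometry at gem-disubstituted C5, Markovnikov attack on the 1,1-disubstituted alkene, the absence of β-hydrogens and the quinone oxidant should secure.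

Step 14
Reactants: 27 methyl 2-[(3R,5S)-5-{7-[(tert-butyldiphenylsilyl)oxy]heptyl}-3,5-dimethyl-1,2-dioxolan-3-yl]acetate
Product: 28 methyl 2-[(3R,5S)-5-(7-hydroxyheptyl)-3,5-dimethyl-1,2-dioxolan-3-yl]acetate
Conditions: HF·pyridine, pyridine, THF, 0 °C to rt
Reagents that add atoms: none
Why: Fluoride-mediated desilylation under buffered, non-basic conditions should spare both the O–O bond and the base-sensitive β-peroxy ester.

Step 15
Reactants: 28 methyl 2-[(3R,5S)-5-(7-hydroxyheptyl)-3,5-dimethyl-1,2-dioxolan-3-yl]acetate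
Product: 29 methyl 2-[(3R,5S)-3,5-dimethyl-5-(7-oxoheptyl)-1,2-dioxolan-3-yl]acetate
Conditions: TEMPO (0.1 equiv), PhI(OAc)2 (1.2 equiv), CH2Cl2, rt
Reagents that add atoms: none
Why: TEMPO/PhI(OAc)2 oxidation stops at the aldehyde and involves neither a reductant nor a base that could attack the peroxide.

Step 16
Reactants: 29 methyl 2-[(3R,5S)-3,5-dimethyl-5-(7-oxoheptyl)-1,2-dioxolan-3-yl]acetate; 30 (triphenylphosphoranylidene)acetaldehyde
Product: 31 methyl 2-[(3R,5S)-3,5-dimethyl-5-[(7E)-9-oxonon-7-en-1-yl]-1,2-dioxolan-3-yl]acetate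
Conditions: Ph3P=CHCHO (1.2 equiv), toluene, 75 °C
Reagents that add atoms: (triphenylphosphoranylidene)acetaldehyde 30, O=CC=P(c1ccccc1)(c1ccccc1)c1ccccc1 (CH–CHO)
Why: Wittig reaction with the stabilised formylmethylene ylide is neutral and E-selective, setting the 7E alkene as an enal, and the fully substituted dioxolane should tolerate the moderate heating.

Step 17
Reactants: 32 (3Z)-hex-3-en-1-ol
Product: 33 5-{[(3Z)-hex-3-en-1-yl]sulfanyl}-1-phenyl-1H-tetrazole
Conditions: 1-phenyl-1H-tetrazole-5-thiol, PPh3, DIAD, THF, 0 °C to rt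
Reagents that add atoms: 1-phenyl-1H-tetrazole-5-thiol, Sc1nnnn1-c1ccccc1
Why: Mitsunobu thioetherification of a primary alcohol with the acidic tetrazole thiol is an SN2 displacement at CH2 that cannot disturb the Z alkene.

Step 18
Reactants: 33 5-{[(3Z)-hex-3-en-1-yl]sulfanyl}-1-phenyl-1H-tetrazole; 15 hydrogen peroxide
Product: 34 5-{[(3Z)-hex-3-en-1-yl]sulfonyl}-1-phenyl-1H-tetrazole
Conditions: (NH4)6Mo7O24·4H2O (0.1 equiv), 30% aq. H2O2 (5 equiv), EtOH, 0 °C to rt
Reagents that add atoms: hydrogen peroxide 15, OO (two O atoms, from two molecules)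
Why: Molybdate-catalysed peroxide oxidation takes the sulfide to the sulfone, while an isolated disubstituted alkene is not epoxidised under these conditions.

Step 19
Reactants: 31 methyl 2-[(3R,5S)-3,5-dimethyl-5-[(7E)-9-oxonon-7-en-1-yl]-1,2-dioxolan-3-yl]acetate; 34 5-{[(3Z)-hex-3-en-1-yl]sulfonyl}-1-phenyl-1H-tetrazole
Product: 36 methyl 2-[(3R,5S)-3,5-dimethyl-5-[(7E,9E,12Z)-pentadeca-7,9,12-trien-1-yl]-1,2-dioxolan-3-yl]acetate, via potassiated sulfone 35 (not isolated)
Conditions: 34 (1.3 equiv), KN(SiMe3)2 (1.25 equiv), DME, −60 °C, 20 min; then 31, −60 °C to rt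
Reagents that add atoms: 5-{[(3Z)-hex-3-en-1-yl]sulfonyl}-1-phenyl-1H-tetrazole 34, CC/C=C\CCS(=O)(=O)c1nnnn1-c1ccccc1 (its six chain carbons)
Why: Julia–Kocienski olefination of an alkyl phenyltetrazolyl sulfone with an α,β-unsaturated aldehyde is the E-selective pairing and should set the 9E alkene, and premetalation of the sulfone keeps free amide base away from the β-peroxy ester.

Compound list
1 | non-8-yn-1-ol | C#CCCCCCCCO | starting material
2 | tert-butyl(non-8-yn-1-yloxy)diphenylsilane | CC(C)(C)[Si](c1ccccc1)(c1ccccc1)OCCCCCCCC#C | intermediate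
3 | trimethylaluminium | C[Al](C)C | starting material
4 | formaldehyde (used as paraformaldehyde) | C=O | starting material
5 | [(1E)-9-[(tert-butyldiphenylsilyl)oxy]-2-methylnon-1-en-1-yl]dimethylalane | CC(C)(C)[Si](c1ccccc1)(c1ccccc1)OCCCCCCC/C(C)=C/[Al](C)C | intermediate (not isolated)
6 | lithium butyl[(1E)-9-[(tert-butyldiphenylsilyl)oxy]-2-methylnon-1-en-1-yl]dimethylalanuide | [Li+].CCCC[Al-](C)(C)/C=C(\C)CCCCCCCO[Si](c1ccccc1)(c1ccccc1)C(C)(C)C | intermediate (not isolated)
7 | (2E)-10-[(tert-butyldiphenylsilyl)oxy]-3-methyldec-2-en-1-ol | CC(C)(C)[Si](c1ccccc1)(c1ccccc1)OCCCCCCC/C(C)=C/CO | intermediate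
8 | [(2R,3R)-3-{7-[(tert-butyldiphenylsilyl)oxy]heptyl}-3-methyloxiran-2-yl]methanol | CC(C)(C)[Si](c1ccccc1)(c1ccccc1)OCCCCCCC[C@@]1(C)O[C@@H]1CO | intermediate
9 | (2S,3R)-3-{7-[(tert-butyldiphenylsilyl)oxy]heptyl}-3-methyloxirane-2-carbaldehyde | CC(C)(C)[Si](c1ccccc1)(c1ccccc1)OCCCCCCC[C@@]1(C)O[C@@H]1C=O | intermediate
10 | methylmagnesium bromide | C[Mg]Br | starting material
11 | (1RS)-1-[(2R,3R)-3-{7-[(tert-butyldiphenylsilyl)oxy]heptyl}-3-methyloxiran-2-yl]ethan-1-ol | CC(C)(C)[Si](c1ccccc1)(c1ccccc1)OCCCCCCC[C@@]1(C)O[C@@H]1C(C)O | intermediate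
12 | (2RS,4R)-11-[(tert-butyldiphenylsilyl)oxy]-4-methylundecane-2,4-diol | CC(C)(C)[Si](c1ccccc1)(c1ccccc1)OCCCCCCC[C@](O)(C)CC(C)O | intermediate
13 | (2RS,4R)-11-[(tert-butyldiphenylsilyl)oxy]-4-hydroxy-4-methylundecan-2-yl methanesulfonate | CC(C)(C)[Si](c1ccccc1)(c1ccccc1)OCCCCCCC[C@](O)(C)CC(C)OS(C)(=O)=O | intermediate (not isolated)
14 | tert-butyl({7-[(2R,4RS)-2,4-dimethyloxetan-2-yl]heptyl}oxy)diphenylsilane | CC(C)(C)[Si](c1ccccc1)(c1ccccc1)OCCCCCCC[C@]1(C)CC(C)O1 | intermediate
15 | hydrogen peroxide | OO | starting material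
16 | (2RS,4S)-11-[(tert-butyldiphenylsilyl)oxy]-4-hydroperoxy-4-methylundecan-2-ol | CC(C)(C)[Si](c1ccccc1)(c1ccccc1)OCCCCCCC[C@@](OO)(C)CC(C)O | intermediate
17 | (2RS,4S)-11-[(tert-butyldiphenylsilyl)oxy]-4-[(2-methoxypropan-2-yl)peroxy]-4-methylundecan-2-ol | CC(C)(C)[Si](c1ccccc1)(c1ccccc1)OCCCCCCC[C@@](OOC(C)(C)OC)(C)CC(C)O | intermediate
18 | (4S)-11-[(tert-butyldiphenylsilyl)oxy]-4-[(2-methoxypropan-2-yl)peroxy]-4-methylundecan-2-one | CC(C)(C)[Si](c1ccccc1)(c1ccccc1)OCCCCCCC[C@@](OOC(C)(C)OC)(C)CC(C)=O | intermediate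
19 | methyltriphenylphosphonium bromide | C[P+](c1ccccc1)(c1ccccc1)c1ccccc1.[Br-] | starting material
20 | methylidenetriphenylphosphorane | C=P(c1ccccc1)(c1ccccc1)c1ccccc1 | intermediate (not isolated)
21 | tert-butyl{[(8S)-8-[(2-methoxypropan-2-yl)peroxy]-8,10-dimethylundec-10-en-1-yl]oxy}diphenylsilane | CC(C)(C)[Si](c1ccccc1)(c1ccccc1)OCCCCCCC[C@@](OOC(C)(C)OC)(C)CC(C)=C | intermediate
22 | tert-butyl{[(8S)-8-hydroperoxy-8,10-dimethylundec-10-en-1-yl]oxy}diphenylsilane | CC(C)(C)[Si](c1ccccc1)(c1ccccc1)OCCCCCCC[C@@](OO)(C)CC(C)=C | intermediate (key-step precursor)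
23 | carbon monoxide | [C-]#[O+] | starting material
24 | methanol | CO | starting material
25 | ({(3R,5S)-5-{7-[(tert-butyldiphenylsilyl)oxy]heptyl}-3,5-dimethyl-1,2-dioxolan-3-yl}methyl)palladium trifluoroacetate (ligand not drawn) | CC(C)(C)[Si](c1ccccc1)(c1ccccc1)OCCCCCCC[C@@]1(C)C[C@](C)(C[Pd]OC(=O)C(F)(F)F)OO1 | intermediate (not isolated)
26 | {2-[(3R,5S)-5-{7-[(tert-butyldiphenylsilyl)oxy]heptyl}-3,5-dimethyl-1,2-dioxolan-3-yl]acetyl}palladium trifluoroacetate (ligand not drawn) | CC(C)(C)[Si](c1ccccc1)(c1ccccc1)OCCCCCCC[C@@]1(C)C[C@](C)(CC(=O)[Pd]OC(=O)C(F)(F)F)OO1 | intermediate (not isolated)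
27 | methyl 2-[(3R,5S)-5-{7-[(tert-butyldiphenylsilyl)oxy]heptyl}-3,5-dimethyl-1,2-dioxolan-3-yl]acetate | CC(C)(C)[Si](c1ccccc1)(c1ccccc1)OCCCCCCC[C@@]1(C)C[C@](C)(CC(=O)OC)OO1 | intermediate (key-step product)
28 | methyl 2-[(3R,5S)-5-(7-hydroxyheptyl)-3,5-dimethyl-1,2-dioxolan-3-yl]acetate | OCCCCCCC[C@@]1(C)C[C@](C)(CC(=O)OC)OO1 | intermediate
29 | methyl 2-[(3R,5S)-3,5-dimethyl-5-(7-oxoheptyl)-1,2-dioxolan-3-yl]acetate | O=CCCCCCC[C@@]1(C)C[C@](C)(CC(=O)OC)OO1 | intermediate
30 | (triphenylphosphoranylidene)acetaldehyde | O=CC=P(c1ccccc1)(c1ccccc1)c1ccccc1 | starting material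
31 | methyl 2-[(3R,5S)-3,5-dimethyl-5-[(7E)-9-oxonon-7-en-1-yl]-1,2-dioxolan-3-yl]acetate | O=C/C=C/CCCCCC[C@@]1(C)C[C@](C)(CC(=O)OC)OO1 | intermediate
32 | (3Z)-hex-3-en-1-ol | CC/C=C\CCO | starting material
33 | 5-{[(3Z)-hex-3-en-1-yl]sulfanyl}-1-phenyl-1H-tetrazole | CC/C=C\CCSc1nnnn1-c1ccccc1 | intermediate
34 | 5-{[(3Z)-hex-3-en-1-yl]sulfonyl}-1-phenyl-1H-tetrazole | CC/C=C\CCS(=O)(=O)c1nnnn1-c1ccccc1 | intermediate
35 | potassium (3Z)-1-[(1-phenyl-1H-tetrazol-5-yl)sulfonyl]hex-3-en-1-ide | CC/C=C\C[CH-]S(=O)(=O)c1nnnn1-c1ccccc1.[K+] | intermediate (not isolated)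
36 | methyl 2-[(3R,5S)-3,5-dimethyl-5-[(7E,9E,12Z)-pentadeca-7,9,12-trien-1-yl]-1,2-dioxolan-3-yl]acetate | CC/C=C\C/C=C/C=C/CCCCCC[C@@]1(C)C[C@](C)(CC(=O)OC)OO1 | target

Total step count: 19. Longest linear sequence: 17 steps (steps 1–16 and 19).

Steps most likely to fail

1. Step 13 (new method).
   - What may go wrong: reduction of the O–OH group by zerovalent palladium or CO before cyclisation; acid-induced rearrangement of the tertiary hydroperoxide; methanol competing as the nucleophile; poor face selection at C3.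
   - Fallback, by known chemistry, sets out from ketone 18 and returns at 27. TsOH·H2O (cat.) in methanol should remove the peroxyketal and let the freed hydroperoxy ketone close to tert-butyl({7-[(3S)-5-methoxy-3,5-dimethyl-1,2-dioxolan-3-yl]heptyl}oxy)diphenylsilane F1 (both methoxy epimers). TiCl4 in CH2Cl2 at −78 °C then ionises F1 to the cyclic peroxycarbenium ion, which 1-methoxy-1-(trimethylsilyloxy)ethene traps to give 27 and its C3 epimer, to be separated by chromatography. This is the established Lewis-acid homologation of 3-alkoxy-1,2-dioxolanes with silyl ketene acetals.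

2. Step 8.
   - What may go wrong: ionisation of the activated oxetane to a free tertiary cation, causing loss of configuration or elimination; opening at the secondary carbon; loss of the silyl ether.
   - Fallback sets out from diol 12 and returns at 18, using diastereomer separation in place of stereospecific opening. The C2 epimers of 12 are separated by chromatography, giving (2S,4R)-11-[(tert-butyldiphenylsilyl)oxy]-4-methylundecane-2,4-diol F2. Classical acid-catalysed perhydrolysis of the tertiary alcohol (50% H2O2, cat. H2SO4, THF, 0 °C) runs through the cation and gives both C4 configurations. Because C2 is now single, the wanted (2S,4S)-11-[(tert-butyldiphenylsilyl)oxy]-4-hydroperoxy-4-methylundecan-2-ol F3 is a diastereomer of the unwanted one and is isolated by chromatography, at the cost of at most half the material. Peroxyketalisation as in step 9 gives (2S,4S)-11-[(tert-butyldiphenylsilyl)oxy]-4-[(2-methoxypropan-2-yl)peroxy]-4-methylundecan-2-ol F4, and Dess–Martin oxidation as in step 10 gives 18.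

3. Step 11.
   - What may go wrong: enolisation of the ketone toward the CH2 next to the peroxy carbon, followed by expulsion of the peroxy group or attack on the O–O bond; incomplete olefination.
   - Fallback sets out from 18 and returns at 22 by a Peterson olefination. Me3SiCH2Li premixed with anhydrous CeCl3 (THF, −78 °C) is a weakly basic organocerium reagent that should add to the ketone to give (4S)-11-[(tert-butyldiphenylsilyl)oxy]-4-[(2-methoxypropan-2-yl)peroxy]-2,4-dimethyl-1-(trimethylsilyl)undecan-2-ol F5. TsOH (cat.) in wet THF then effects the acid-type Peterson elimination and cleaves the peroxyketal in the same operation, giving 22 directly.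

Further compounds
F1 | step 13 | tert-butyl({7-[(3S)-5-methoxy-3,5-dimethyl-1,2-dioxolan-3-yl]heptyl}oxy)diphenylsilane | CC(C)(C)[Si](c1ccccc1)(c1ccccc1)OCCCCCCC[C@@]1(C)CC(C)(OC)OO1
F2 | step 8 | (2S,4R)-11-[(tert-butyldiphenylsilyl)oxy]-4-methylundecane-2,4-diol | CC(C)(C)[Si](c1ccccc1)(c1ccccc1)OCCCCCCC[C@](O)(C)C[C@H](C)O
F3 | step 8 | (2S,4S)-11-[(tert-butyldiphenylsilyl)oxy]-4-hydroperoxy-4-methylundecan-2-ol | CC(C)(C)[Si](c1ccccc1)(c1ccccc1)OCCCCCCC[C@@](OO)(C)C[C@H](C)O
F4 | step 8 | (2S,4S)-11-[(tert-butyldiphenylsilyl)oxy]-4-[(2-methoxypropan-2-yl)peroxy]-4-methylundecan-2-ol | CC(C)(C)[Si](c1ccccc1)(c1ccccc1)OCCCCCCC[C@@](OOC(C)(C)OC)(C)C[C@H](C)O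
F5 | step 11 | (4S)-11-[(tert-butyldiphenylsilyl)oxy]-4-[(2-methoxypropan-2-yl)peroxy]-2,4-dimethyl-1-(trimethylsilyl)undecan-2-ol | CC(C)(C)[Si](c1ccccc1)(c1ccccc1)OCCCCCCC[C@@](OOC(C)(C)OC)(C)CC(C)(O)C[Si](C)(C)C
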